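If you can pin down just one number well, first ask which number the answers can feel.

| flask | starting material | protic impurity | temperature | remark | time |
|---|---|---|---|---|---|
| Wednesday's | 1 M | 0.030 M | −30 °C | run made earlier |  |
| Sunday's | 2.2 M | 0.030 M | 0 °C | run made earlier |  |
| Tuesday's | 1.5 M | 0.060 M | −30 °C | run made earlier |  |
| zeta | 1.5 M | 0.0300 M | 0 °C |  | 15 h |
| alpha | 1.5 M | 0.0300 M |  | at −25 °C until 8.0 h, from then on at 25 °C | 15 h |
| beta | 1.5 M | 0.0300 M | −25 °C |  | 15 h |
| theta | 1.5 M | 0.0300 M | 25 °C |  | 15 h |

| run | time / h | intermediate A / % | target / % |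
|---|---|---|---|
| Wednesday's | 6.00 | 0 | 0 |
| Wednesday's | 12.0 | 1.7 | 0.2 |
| Wednesday's | 20.0 | 1.4 | 0 |
| Wednesday's | 25.0 | 2.4 | 0.9 |
| Wednesday's | 40.0 | 3.4 | 0.4 |
| Wednesday's | 48.0 | 3.4 | 0 |
| Sunday's | 1.00 | 5.9 | 0 |
| Sunday's | 1.33 | 7.5 | 0.5 |
| Sunday's | 2.00 | 10.9 | 0 |
| Sunday's | 3.00 | 16.8 | 0.2 |
| Sunday's | 5.00 | 25.9 | 0 |
| Sunday's | 8.00 | 38.4 | 0.1 |
| Sunday's | 12.0 | 52.0 | 0 |
| Tuesday's | 4.00 | 0 | 0 |
| Tuesday's | 12.0 | 2.4 | 0 |
| Tuesday's | 25.0 | 0 | 0.6 |
| Tuesday's | 40.0 | 4.8 | 0.5 |
| Tuesday's | 48.0 | 2.0 | 1.0 |

(each reading ± 1 percentage point)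

- the flask with the highest amount of intermediate A, in percent of the starting material charged ("all alike" if they lie within 1.5 percentage points) (zeta / alpha / beta / theta / all alike)
- final intermediate A, as a percentage of the starting material charged, in zeta
- final intermediate A, as a percentage of the starting material charged, in alpha
- final intermediate A, as a percentage of the starting material charged, in beta
- final intermediate A, as a percentage of the starting material charged, in theta

- steps thought possible: intermediate B -> target; starting material + protic impurity -> quenched substrate; starting material -> intermediate A; intermediate A -> intermediate B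

1. Protic impurity. With c(protic impurity) at 0.0300 M against c(starting material) at 1.5 M, it can take 2.00% of the charge, one for one. So a 10% error in it moves the usable charge by 0.2 percentage points.

2. The leak from intermediate A to intermediate B. Sunday's target stays within the scatter of zero up to 12.0 h, so at 0 °C you can't read this leak. At 25 °C it is unmeasured, and that uncertainty sits on theta and alpha.

3. The rate constant k of starting material to intermediate A. Use the lifetime count n, the rate constant times the time allowed (a Damköhler number). For first-order loss, the share unconverted is exp(−n). A small fractional error in k then shifts the yield by that fraction times n·exp(−n), which peaks at one lifetime. That is the crossing, with the leak set aside: well below it the yield follows k, and well above it the charge caps the yield and k stops mattering.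

4. The number. Sunday's last reading gives k0 = 0.0612 h⁻¹ at 0 °C, and its reading at 5.00 h gives 0.0600 h⁻¹, so the curve reads as first order. Zeta's lifetime count is 0.917, right at the crossing. Your own reckoning for zeta is 58.8%. With sensitivity 0.359, a 10% error in k0 moves zeta by 3.6 points.

5. The forecast: alpha highest, with zeta 59%, alpha 88%, beta 2.4% and theta 80%. Its ground for the ranking: “Alpha spends less time warm, so it should retain more A than theta.”

6. The result: alpha highest, with zeta 59.1%, alpha 88.9%, beta 2.59% and theta 78.3%.

    intermediate B → target (k = 6.30 × 10⁻⁵ s⁻¹, Ea = 96.0 kJ mol⁻¹)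
    starting material + protic impurity → quenched substrate (k = 0.00540 M⁻¹ s⁻¹, Ea = 55.0 kJ mol⁻¹)
    starting material → intermediate A (k = 3.30 × 10⁻⁴ s⁻¹, Ea = 80.0 kJ mol⁻¹)
    intermediate A → intermediate B (k = 4.40 × 10⁻⁶ s⁻¹, Ea = 103 kJ mol⁻¹)
    (constants at 25 °C)

Theta stands 76 points above beta. With the temperature taken off starting material to intermediate A, that gap becomes −0.3 points, the largest single effect. Beta ends below the crossing at 4.58% conversion and theta far above it at 100%. Zeta, reckoned at 0.917 lifetimes, lies between them at 61.3%.

7. A second flask. Beta repeated at 0 °C has zeta's charge, temperature and time, so its count is again 0.917. That gives 58.8% intermediate A and 39.2% starting material left. The computed flask gives 59.1% and 38.7%.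

(Readings and results were generated by integration for an exercise; noise was put on by code.)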